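## Structural features

The target is a ten-membered carbocycle (C1–C10) cis-fused at C6–C7 to an α-methylene-γ-butyrolactone (O6–C12(=O)–C11(=C13H2)–C7). The carbocycle holds a cross-conjugated dienone, C1=C10(CH3)–C2(=O)–C3=C4(CH3), in which both trisubstituted alkenes are Z, and a single methylene, C9. Four contiguous stereocentres follow one another: C5 (S, free hydroxyl), C6 (R, lactone oxygen), C7 (R, ring fusion) and C8 (S, tiglate). O5 and O6 are cis on the ring, C11 is cis to O6, and O8 is trans to C11. The fragile groups are the exo-methylene lactone (a Michael acceptor), the tiglate, which sits β to the γ-acidic C9 and can leave by vinylogous elimination, and the Z-γ-hydroxy enone, which can isomerise or close onto C2. The real difficulty is a medium ring with two Z enones on one carbonyl, together with the C7/C8 pair that has to be set on a flexible ring. The key step uses the fact that C2–C3=C4(CH3)–C5(O)–C6(O)–C7 is a cis-dioxygenated methylcyclohexene whose ends C2 and C7 are joined in the target by the four-carbon bridge C1–C10–C9–C8. A propynyl group on C2 (C1≡C10–CH3) and a vinyl group on C7 (C8=C9) therefore form a 3-oxy-1,5-enyne that can expand the six-membered ring to the ten-membered dienone in one [3,3] shift. C5 and C6 come from the cis-diol of (−)-quinic acid.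

## Logic of the disconnections

30 ⇒ 29: the O5–Si bond is cut. O5 has to be masked while the C8 hydroxyl is free and acylated. The forward step needs a fluoride source that spares the ester, the lactone and the enones.

29 ⇒ 27 + 28: the acyl C–O8 bond is cut. This removes the only side chain and leaves the complete bicyclic core. The forward acylation goes with retention, so 27 must already have the C8 configuration of the target.

27 ⇒ 24 + 25: C11=C13 is cut (olefination) and then C7–C11 (epoxide alkylation), which returns O8 to an oxirane. This removes the lactone ring and two stereocentres at once. The forward step needs backside attack at C7 by a carbanion tethered to O6, so the oxirane must lie trans to O6.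

24 ⇒ 23: the two C–O bonds of the oxirane are cut, giving the Z alkene C7=C8. The forward step must be selective for the one electron-rich alkene and for the face anti to O6.

23 ⇒ 22 ⇒ 20 + 21: the O5–Si bond and then the O6–acyl bond are cut. The two-carbon lactone unit and the phosphorus handle come from 21. The forward step has to tell O6 from O5 in a cis-diol.

20 ⇒ 19: the two acetal C–O bonds are re-formed, which returns the diol to the protected form that survives strong base.

19 ⇒ 16: retro-[3,3]. C9–C10 is cut and C2–C7 is re-formed, which contracts the ten-membered ring to a cyclohexene and removes the whole dienone. The forward step needs the 3-oxy-1,5-enyne with propynyl and vinyl gauche, and it fixes the geometry of C7=C8 through the configuration at C2.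

16 ⇒ 12 + 13: the C1–C2 bond is cut (acetylide addition to the ketone). The forward step must avoid enolisation of the sensitive ketone and control the face of attack.

12 ⇒ 11 ⇒ 8 + 9: the C8=C9 unsaturation is masked as a sulfoxide, and then the C7–C8 bond is cut (enolate Michael addition). The forward step needs the kinetic α′ enolate and attack trans to O6.

8 ⇒ 7 ⇒ 6: the C3=C4 unsaturation is removed and the C4–CH3 bond is cut (conjugate addition followed by dehydrogenation). The forward step needs a regiodefined enol derivative.

6 ⇒ 4 ⇒ 3 ⇒ 2 ⇒ 1: the C3=C4 alkene goes back to a β-hydroxy ketone, the ketone to a 1,2-diol (glycol cleavage), the diol to a lactone, and the lactone acetonide to the chiral-pool acid. All of these are functional-group changes on an intact ring that already holds C5 and C6.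

## Other disconnections considered

Alternative 1: the cut is at C1–C2 and C2–C3, with carbon monoxide as C2. The forward step is a carbonylative Stille macrocyclisation (Pd2(dba)3, AsPh3, CO) of the seco Z-alkenyl iodide / Z-alkenylstannane A2 to the silyl ether A1, which is identical with 29.
- In its favour: both enone geometries come from stereodefined alkenyl partners. This is equal to the chosen plan for C3=C4 and better for C1=C10, which in the chosen plan rests on a protonation. The four stereocentres, the lactone and the tiglate are in place before ring closure, so only desilylation follows, and here the alternative is better than the chosen plan. The conditions are neutral, which is also better.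
- Against it: a ten-membered ring must be closed by a palladium coupling in competition with oligomerisation and with direct, CO-free coupling. A2 needs C5–C8 built from acyclic material and two Z-trisubstituted alkenyl metal or halide ends. The exo-methylene lactone and the stannane are exposed to palladium.
- Comparison: the chosen plan pays no cyclisation entropy and takes C5/C6 from the chiral pool, but it must build C7/C8 on the macrocycle. In step count the chosen plan (17 steps) is expected to be equal or shorter.

Alternative 2: the cut is at C5–C6. In one flask the furan A4 is opened by singlet oxygen and Me2S to the Z-keto-enal A5, and DBU then closes the ring by vinylogous aldol addition of the butenolide γ-carbon to give A3.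
- In its favour: the furan guarantees the Z geometry of C3=C4 (equal to the chosen plan). A4 is assembled convergently from two simple halves, which is better in convergence. Ring closure and dienone appear in one operation (equal).
- Against it: C5 and C6 are created in the ring-closing step under only remote control from C8, whereas the chosen plan inherits both (chosen plan better). Singlet oxygen can also react with the trisubstituted C1=C10 alkene in an ene reaction. DBU can isomerise the Z-enedione and eliminate the tiglate through C9. A3 still needs transposition of the C7=C11 alkene to the exocyclic position with control at C7.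
- Comparison: the alternative is milder in its ring closure, but it leaves three stereochemical problems open after the key step where the chosen plan leaves two, both settled by stereospecific reactions.

Alternative 3: the cut is at C8–C9. The forward step is a BF3·OEt2-mediated vinylogous Mukaiyama aldol macrocyclisation of the aldehyde / 2-silyloxydiene A7 to the alcohol A6, which is identical with 27.
- In its favour: the endgame coincides with the last two steps of the chosen plan (equal). C5–C7 and the lactone are preset, and the C1=C10 enone is formed in the same step.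
- Against it: C8 is created during macrocyclisation with only 1,2-induction from C7. The aldehyde of A7 is β to the lactone oxygen and α to an epimerisable centre, so elimination and epimerisation threaten. The Lewis acid meets a silyl ether and an exo-methylene lactone. The Z geometry of C1=C10 is not intrinsic to a vinylogous aldol.
- Comparison: the chosen plan sets C8 by an SN2 opening and forms the ring without a cyclisation, which is mechanistically safer. A7 needs its own stereoselective synthesis, so no gain in steps is expected.

Key step: step 10

Remark on the chemistry: of the two C2 epimers of the rearrangement substrate, the route uses the one with propynyl cis to vinyl (anti to the dioxolane). Convex-face addition should deliver this epimer, and it leads to the Z alkene at C7=C8, from which C8 gets the target configuration without an inversion. The other epimer would give the E alkene and is treated as a fallback.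

## Steps

Step 1
Reactants: 1 (−)-quinic acid
Product: 2 3,4-O-isopropylidene-1,5-quinide (γ-lactone of quinic acid with the cis-diol as acetonide)
Conditions: Me2C(OMe)2, TsOH (cat.), acetone, reflux
Reagents that add atoms: 2,2-dimethoxypropane, COC(C)(C)OC
Why: Acid-catalysed transketalisation protects the only cis-1,2-diol while the carboxyl lactonises onto the remaining syn hydroxyl; no stereocentre is touched.

Step 2
Reactants: 2 3,4-O-isopropylidene-1,5-quinide
Product: 3 triol: 1-(hydroxymethyl)cyclohexane-1,3,4,5-tetrol 3,4-acetonide (tertiary OH, CH2OH, one secondary OH trans to the dioxolane)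
Conditions: NaBH4, EtOH, 0 °C → rt
Reagents that add atoms: none
Why: Hydride reduction of the strained α-hydroxy lactone gives the primary alcohol and leaves the acetonide intact.

Step 3
Reactants: 3 triol
Product: 4 3-hydroxy-4,5-(isopropylidenedioxy)cyclohexan-1-one (hydroxyl trans to the dioxolane)
Conditions: NaIO4, pH 7 phosphate buffer, H2O, 0 °C → rt
Reagents that add atoms: none
Why: Malaprade glycol cleavage of the tertiary-OH/CH2OH pair removes the former carboxyl carbon as formaldehyde and leaves the ketone that becomes C2.

Step 4
Reactants: 4 β-hydroxy ketone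
Product: 6 (4S,5R)-4,5-(isopropylidenedioxy)cyclohex-2-en-1-one, via β-mesyloxy ketone 5 (not isolated)
Conditions: MsCl, Et3N, CH2Cl2, 0 °C → rt
Reagents that add atoms: none
Why: Mesylation followed by E1cB elimination gives the enone; the dioxolane oxygen on the other β-carbon is held out of alignment with the enolate and stays.

Step 5
Reactants: 6 enone
Product: 7 trimethylsilyl enol ether: 3-methyl-4,5-(isopropylidenedioxy)-1-(trimethylsilyloxy)cyclohex-1-ene, methyl trans to the neighbouring oxygen
Conditions: Me2CuLi (MeLi, CuI), TMSCl, Et2O–THF, −78 °C; Et3N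
Reagents that add atoms: lithium dimethylcuprate, [Li+].C[Cu-]C; chlorotrimethylsilane, C[Si](C)(C)Cl
Why: Silyl-accelerated conjugate addition of the cuprate puts the C4 methyl on the β-carbon anti to the C5 oxygen and traps the regiodefined enolate; the new centre is removed in step 6.

Step 6
Reactants: 7 silyl enol ether
Product: 8 (4S,5R)-4,5-(isopropylidenedioxy)-3-methylcyclohex-2-en-1-one
Conditions: Pd(OAc)2 (10 mol %), O2 (1 atm), DMSO, 40 °C
Reagents that add atoms: none
Why: Saegusa–Ito dehydrogenation: divalent palladium binds C3 anti to the neighbouring methyl, that is syn to H4, and β-hydride elimination restores the C3=C4 enone with its methyl group; dioxygen returns zerovalent palladium to Pd(OAc)2.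

Step 7
Reactants: 8 methyl enone; 9 phenyl vinyl sulfoxide
Product: 11 (4S,5R,6R)-4,5-(isopropylidenedioxy)-3-methyl-6-[2-(phenylsulfinyl)ethyl]cyclohex-2-en-1-one (side chain trans to the adjacent oxygen; both configurations at sulfur), via lithium dienolate 10 (not isolated)
Conditions: LDA, THF, −78 °C; 9, −78 → −30 °C; AcOH
Reagents that add atoms: none
Why: Kinetic deprotonation at the α′ carbon C7 gives the cross-conjugated enolate, which adds in Michael fashion to the vinyl sulfoxide (a vinyl cation equivalent) on the convex face, so the chain is trans to O6; the dioxolane C6–O bond overlaps poorly with the enolate, which holds back β-elimination at low temperature.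

Step 8
Reactants: 11 sulfoxide
Product: 12 (4S,5R,6R)-4,5-(isopropylidenedioxy)-3-methyl-6-vinylcyclohex-2-en-1-one
Conditions: NaHCO3, toluene, 110 °C
Reagents that add atoms: none
Why: Thermal syn-elimination of benzenesulfenic acid (sulfoxide pyrolysis) unveils the vinyl group; only the CH2 next to C7 has β-hydrogens, and the buffer keeps the β,γ-unsaturated ketone out of conjugation.

Step 9
Reactants: 12 vinyl ketone; 13 propyne
Product: 16 (1R,4S,5R,6R)-4,5-(isopropylidenedioxy)-3-methyl-1-(prop-1-ynyl)-6-vinylcyclohex-2-en-1-ol (propynyl cis to vinyl, hydroxyl cis to the dioxolane), via 1-propynyllithium 14 (not isolated), via dichloro(prop-1-ynyl)cerium 15 (not isolated)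
Conditions: 13, n-BuLi, THF, −78 °C; CeCl3, −78 °C; then 12; H2O
Reagents that add atoms: none
Why: Organocerium 1,2-addition avoids enolisation at the doubly activated C7–H; the slim alkynyl nucleophile should attack axially on the convex face of the half-chair that has vinyl and O6 equatorial, anti to the dioxolane, which puts propynyl cis to vinyl. This centre is lost in step 10, but its configuration decides the geometry of C7=C8.

Step 10
Reactants: 16 propynyl vinyl cyclohexenol
Product: 19 (2Z,5Z,7R,8S,9Z)-7,8-(isopropylidenedioxy)-3,9-dimethylcyclodeca-2,5,9-trien-1-one (target numbering: C2 ketone, Z-C1=C10, Z-C3=C4, Z-C7=C8, C5/C6 acetonide), via potassium alkoxide 17 (not isolated), via potassium allenolate 18 (not isolated)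
Conditions: KH, 18-crown-6, THF, 0 → 25 °C; AcOH–THF, −78 °C
Reagents that add atoms: none
Why: KH with the crown ether gives the free potassium alkoxide 17, whose oxyanion weakens C2–C7, and a charge-accelerated [3,3] shift (anionic acetylenic oxy-Cope rearrangement) joins the alkyne terminus C10 to the vinyl terminus C9 while C2–C7 breaks. The closest known reaction type is the anionic oxy-Cope ring expansion of 1-alkynyl-2-vinylcycloalkanols to medium-ring 2,6-dienones through allenolates. The ten-membered ring is not closed by a cyclisation; it arises by four-atom ring expansion of the cyclohexene through a six-centre transition state, so no medium-ring entropy is paid. No stereocentre is formed: C2 and C7 become trigonal and C5/C6 are untouched. In the half-chair with propynyl axial and vinyl and O6 equatorial, the vinyl terminus must swing toward the axial alkyne, that is toward C6, so C6 and C9 end cis and C7=C8 is Z (the C2 epimer would give E). C3=C4 stays Z as the former ring alkene, and allenolate 18 is protonated at C1 from outside the ring, on the side of the exocyclic methyl, which gives the ring-cis Z enone that is also the more stable geometry. The step needs periselectivity for the enyne over the 1,5-diene through C3=C4, which the equatorial vinyl secures because it cannot reach C4, and the dioxolane survives because the cross-conjugated allenolate puts no charge β to either oxygen. The cold acidic quench avoids deprotonation of the doubly activated C9.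

Step 11
Reactants: 19 macrocyclic acetonide
Product: 20 (2Z,5Z,7R,8S,9Z)-7,8-dihydroxy-3,9-dimethylcyclodeca-2,5,9-trien-1-one (cis-diol at C5/C6 of the target numbering)
Conditions: AcOH–H2O–THF (3:1:1), 40 °C
Reagents that add atoms: none
Why: Mild aqueous acid hydrolysis of the isopropylidene acetal; the dioxolane on the medium ring is allylic on both sides and strained, so it should cleave under conditions that leave the skipped dienone alone.

Step 12
Reactants: 20 diol; 21 diethylphosphonoacetic acid
Product: 22 O6 mono-ester: the C6 hydroxyl of 20 as its (diethoxyphosphoryl)acetate, C5 hydroxyl free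
Conditions: 21 (1.05 equiv), DIC, DMAP (5 mol %), CH2Cl2, −20 °C
Reagents that add atoms: none
Why: Steglich esterification with one equivalent of acid at low temperature should take the less hindered O6 hydroxyl (next to C7–H) in preference to O5, which is flanked by the C4 methyl and can hydrogen-bond to the C2 carbonyl.

Step 13
Reactants: 22 mono-ester
Product: 23 O5-triethylsilyl ether of 22
Conditions: TESCl, imidazole, DMF, 0 °C
Reagents that add atoms: chlorotriethylsilane, CC[Si](CC)(CC)Cl
Why: Silylation of the only free hydroxyl; O5 is masked before the C8 hydroxyl is set free, so that the later tigloylation is unambiguous.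

Step 14
Reactants: 23 silyl ether
Product: 24 C7–C8 cis-epoxide of 23 with the oxirane oxygen trans to the O6 acyloxy group
Conditions: mCPBA, NaHCO3, CH2Cl2, 0 °C
Reagents that add atoms: 3-chloroperbenzoic acid, OOC(=O)c1cccc(Cl)c1
Why: Prilezhaev epoxidation of the only electron-rich alkene. Allylic 1,3-strain in the Z alkene puts H6 in the alkene plane and the C6–C5 ring bond over one face, so the peracid should enter from the periphery, anti to that bond and trans to O6, as is usual for medium-ring Z-cycloalkenyl derivatives.

Step 15
Reactants: 24 epoxy phosphonoacetate; 25 formaldehyde (as paraformaldehyde)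
Product: 27 O5-triethylsilyl 8-hydroxy α-methylene lactone (the des-tigloyl target as its O5 silyl ether; 5S,6R,7R,8S), via sodium phosphono-lactone carbanion 26 (not isolated)
Conditions: NaHMDS (1.0 equiv), THF, −78 → 0 °C; then (CH2O)n, 0 → 25 °C
Reagents that add atoms: none
Why: One equivalent of base gives the phosphonate-stabilised ester carbanion, which opens the epoxide at C7 by 5-exo attack with inversion (intramolecular epoxide alkylation); C11 ends cis to O6, and the C8 alkoxide, already in the target configuration, is quenched by the acidic C11–H. The resulting carbanion 26 undergoes Horner–Wadsworth–Emmons olefination with formaldehyde to give the exo-methylene lactone; the epoxide has served as a protected C8 hydroxyl up to this point.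

Step 16
Reactants: 27 hydroxy lactone; 28 tiglic acid
Product: 29 O5-triethylsilyl ether of the target
Conditions: 28, DIC, DMAP, CH2Cl2, 0 → 25 °C
Reagents that add atoms: none
Why: Steglich esterification of the only free hydroxyl with retention at C8; tiglic acid is the stable E isomer and should not isomerise under DMAP catalysis.

Step 17
Reactants: 29 silyl ether
Product: 30 target, CNP0230565.3
Conditions: HF·pyridine, pyridine, THF, 0 °C
Reagents that add atoms: none
Why: Buffered fluoride cleaves the Si–O bond of the triethylsilyl ether under conditions that spare the tiglate, the exo-methylene lactone and the Z-γ-hydroxy enone.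

## Compound list

1 | (−)-quinic acid | C1[C@H]([C@H]([C@@H](C[C@@]1(C(=O)O)O)O)O)O | starting material
2 | 3,4-O-isopropylidene-1,5-quinide | C1[C@H]2OC(C)(C)O[C@H]2[C@H]2C[C@]1(O)C(=O)O2 | intermediate
3 | 1-(hydroxymethyl)cyclohexane-1,3,4,5-tetrol 3,4-acetonide | C1[C@H]2OC(C)(C)O[C@H]2[C@H](O)C[C@]1(O)CO | intermediate
4 | 3-hydroxy-4,5-(isopropylidenedioxy)cyclohexan-1-one | C1[C@H]2OC(C)(C)O[C@H]2[C@H](O)CC1=O | intermediate
5 | 3-(methanesulfonyloxy)-4,5-(isopropylidenedioxy)cyclohexan-1-one | C1[C@H]2OC(C)(C)O[C@H]2[C@H](OS(C)(=O)=O)CC1=O | intermediate (not isolated)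
6 | (4S,5R)-4,5-(isopropylidenedioxy)cyclohex-2-en-1-one | O=C1C=C[C@@H]2OC(C)(C)O[C@@H]2C1 | intermediate
7 | 3-methyl-4,5-(isopropylidenedioxy)-1-(trimethylsilyloxy)cyclohex-1-ene | C[Si](C)(C)OC1=C[C@@H](C)[C@@H]2OC(C)(C)O[C@@H]2C1 | intermediate
8 | (4S,5R)-4,5-(isopropylidenedioxy)-3-methylcyclohex-2-en-1-one | O=C1C=C(C)[C@@H]2OC(C)(C)O[C@@H]2C1 | intermediate
9 | phenyl vinyl sulfoxide | C=CS(=O)c1ccccc1 | starting material
10 | lithium cross-conjugated dienolate of 8 | [Li+].[O-]C1=C[C@H]2OC(C)(C)O[C@H]2C(C)=C1 | intermediate (not isolated)
11 | (4S,5R,6R)-4,5-(isopropylidenedioxy)-3-methyl-6-[2-(phenylsulfinyl)ethyl]cyclohex-2-en-1-one | O=C1C=C(C)[C@@H]2OC(C)(C)O[C@@H]2[C@H]1CCS(=O)c1ccccc1 | intermediate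
12 | (4S,5R,6R)-4,5-(isopropylidenedioxy)-3-methyl-6-vinylcyclohex-2-en-1-one | O=C1C=C(C)[C@@H]2OC(C)(C)O[C@@H]2[C@H]1C=C | intermediate
13 | propyne | CC#C | starting material
14 | 1-propynyllithium | [Li]C#CC | intermediate (not isolated)
15 | dichloro(prop-1-ynyl)cerium | Cl[Ce](Cl)C#CC | intermediate (not isolated)
16 | (1R,4S,5R,6R)-4,5-(isopropylidenedioxy)-3-methyl-1-(prop-1-ynyl)-6-vinylcyclohex-2-en-1-ol | O[C@]1(C#CC)C=C(C)[C@@H]2OC(C)(C)O[C@@H]2[C@H]1C=C | intermediate
17 | potassium alkoxide of 16 | [K+].[O-][C@]1(C#CC)C=C(C)[C@@H]2OC(C)(C)O[C@@H]2[C@H]1C=C | intermediate (not isolated)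
18 | potassium allenolate of the ten-membered ring (allene axis not specified) | [K+].[O-]C1=C=C(C)C/C=C\[C@H]2OC(C)(C)O[C@H]2/C(C)=C\1 | intermediate (not isolated)
19 | (2Z,5Z,7R,8S,9Z)-7,8-(isopropylidenedioxy)-3,9-dimethylcyclodeca-2,5,9-trien-1-one | O=C1/C=C(/C)C/C=C\[C@H]2OC(C)(C)O[C@H]2/C(C)=C\1 | intermediate
20 | (2Z,5Z,7R,8S,9Z)-7,8-dihydroxy-3,9-dimethylcyclodeca-2,5,9-trien-1-one | O=C1/C=C(/C)C/C=C\[C@@H](O)[C@@H](O)/C(C)=C\1 | intermediate
21 | diethylphosphonoacetic acid | OC(=O)CP(=O)(OCC)OCC | starting material
22 | O6 (diethoxyphosphoryl)acetate of 20 | O=C1/C=C(/C)C/C=C\[C@@H](OC(=O)CP(=O)(OCC)OCC)[C@@H](O)/C(C)=C\1 | intermediate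
23 | O5-triethylsilyl ether of 22 | O=C1/C=C(/C)C/C=C\[C@@H](OC(=O)CP(=O)(OCC)OCC)[C@@H](O[Si](CC)(CC)CC)/C(C)=C\1 | intermediate
24 | C7–C8 cis-epoxide of 23, oxirane trans to O6 | O=C1/C=C(/C)C[C@@H]2O[C@@H]2[C@@H](OC(=O)CP(=O)(OCC)OCC)[C@@H](O[Si](CC)(CC)CC)/C(C)=C\1 | intermediate
25 | formaldehyde (as paraformaldehyde) | C=O | starting material
26 | sodium salt of the α-(diethoxyphosphoryl) lactone carbanion with free C8 hydroxyl | [Na+].CCOP(=O)(OCC)[C-]1C(=O)O[C@@H]2[C@H]1[C@@H](O)C/C(C)=C\C(=O)/C=C(/C)[C@@H]2O[Si](CC)(CC)CC | intermediate (not isolated)
27 | O5-triethylsilyl des-tigloyl target (8-hydroxy α-methylene lactone) | C=C1C(=O)O[C@@H]2[C@H]1[C@@H](O)C/C(C)=C\C(=O)/C=C(/C)[C@@H]2O[Si](CC)(CC)CC | intermediate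
28 | tiglic acid | C/C=C(\C)C(=O)O | starting material
29 | O5-triethylsilyl ether of the target | C=C1C(=O)O[C@@H]2[C@H]1[C@@H](OC(=O)/C(C)=C/C)C/C(C)=C\C(=O)/C=C(/C)[C@@H]2O[Si](CC)(CC)CC | intermediate
30 | CNP0230565.3 | C=C1C(=O)O[C@@H]2[C@H]1[C@@H](OC(=O)/C(C)=C/C)C/C(C)=C\C(=O)/C=C(/C)[C@@H]2O | target

Total: 17 steps. Longest linear sequence: 17 steps (1 → 30).

## Least certain steps

**Step 10 (key step).** The alkoxide may expel the propynyl anion by retro-addition before it rearranges. Part of the material may react through the other half-chair and give the E alkene at C7=C8. After protonation, residual base can deprotonate the doubly activated C9 and move the skipped alkene into conjugation or scramble the C1=C10 geometry. The cause in each case is that a strained medium-ring allenolate is generated under strongly basic conditions. The fallback replaces the alkyne by an alkene and adds the second unsaturation afterwards. It sets out from 12: (E)-prop-1-enyllithium with CeCl3 gives the propenyl vinyl cyclohexenol F1. KH and 18-crown-6 bring about the classical anionic oxy-Cope ring expansion of the 1,2-dialkenyl carbinol, and TMSCl traps the enolate as the silyl dienol ether F2. Saegusa–Ito dehydrogenation with Pd(OAc)2 then introduces C1=C10, and the sequence comes back to the route at 19.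

**Step 9.** Poor facial selectivity is the most likely problem. Attack anti to the equatorial vinyl group, on the dioxolane face, competes with convex-face axial attack and would give the C2 epimer, which rearranges to the E alkene. The fallback uses that epimer in a parallel sequence. It sets out from 12, and its first compound is the epimeric carbinol F3.
- KH with 18-crown-6 gives the E-configured macrocyclic acetonide F4, and aqueous acetic acid gives the E-diol F5.
- mCPBA, directed by the C6 hydroxyl, gives the trans-epoxy diol F6. The ring holds the C6–C5 bond perpendicular to the E alkene, so the hydroxyl sits near 130° to the alkene plane, which is the geometry that hydrogen-bonded peracid delivery prefers; the oxirane oxygen at C7 then lies anti to O6.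
- Selective O6 phosphonoacetylation gives F7, and silylation gives F8.
- NaHMDS and then formaldehyde give the C8-epimeric hydroxy lactone F9.
- Mitsunobu esterification with 28 (PPh3, DIAD) inverts C8, and the sequence comes back to the route at 29.

**Step 15.** Two processes compete with the 5-exo alkylation. Deprotonation at C9 would open the neighbouring epoxide by vinylogous β-elimination. Attack of the C8 alkoxide on phosphorus would lead to Wadsworth–Emmons cyclopropanation. The C8 hydroxyl could also take over the lactone carbonyl by translactonisation once it is free. The fallback uses a more nucleophilic carbanion that carries no phosphorus and is generated by a weaker base. It sets out from 20: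
- monoallyl malonate, DIC and DMAP give the O6 allyl malonate F10;
- TESCl gives F11, and mCPBA gives the epoxide F12;
- Cs2CO3 in MeCN closes the α-(allyloxycarbonyl) lactone F13;
- Pd(PPh3)4 with morpholine removes the allyl group, and aqueous formaldehyde with Et2NH then effects decarboxylative Mannich methylenation, which comes back to the route at 27.

**Step 12.** Poor discrimination between O6 and O5, or migration of the acyl group from O6 to the neighbouring O5, would give the wrong ester, because the two hydroxyls differ only in their steric surroundings. The fallback separates protection from acylation. It sets out from 20: TESOTf and 2,6-lutidine give the bis-silyl ether F14. HF·pyridine in pyridine–THF at −20 °C removes the less hindered O6 silyl group to give the O5 mono-silyl ether F15. Esterification of its single hydroxyl with 21 (DIC, DMAP) comes back to the route at 23.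

**Step 7.** Loss of the C6 oxygen by β-elimination from the enolate, followed by aromatisation, and a second Michael addition by the equilibrated adduct anion are the likely failures, because the sulfoxide acceptor needs warming above −78 °C. The fallback uses an electrophile that reacts at −78 °C. It sets out from 8: the lithium enolate is added to (phenylselanyl)acetaldehyde to give the β-hydroxy selenide F16, and MsCl with Et3N brings about anti-elimination of the selenium and oxygen groups to the vinyl group, which comes back to the route at 12.

## Further compounds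

F1 | step 10 | 4,5-(isopropylidenedioxy)-3-methyl-1-[(E)-prop-1-enyl]-6-vinylcyclohex-2-en-1-ol (propenyl cis to vinyl) | O[C@]1(/C=C/C)C=C(C)[C@@H]2OC(C)(C)O[C@@H]2[C@H]1C=C
F2 | step 10 | trimethylsilyl dienol ether of the ring-expanded ketone (C10 methyl centre and enol ether geometry unspecified) | C[Si](C)(C)OC1=CC(C)C/C=C\[C@H]2OC(C)(C)O[C@H]2/C(C)=C\1
F3 | step 9 | (1S,4S,5R,6R)-4,5-(isopropylidenedioxy)-3-methyl-1-(prop-1-ynyl)-6-vinylcyclohex-2-en-1-ol (propynyl trans to vinyl) | O[C@@]1(C#CC)C=C(C)[C@@H]2OC(C)(C)O[C@@H]2[C@H]1C=C
F4 | step 9 | (2Z,5E,7R,8S,9Z)-7,8-(isopropylidenedioxy)-3,9-dimethylcyclodeca-2,5,9-trien-1-one | O=C1/C=C(/C)C/C=C/[C@H]2OC(C)(C)O[C@H]2/C(C)=C\1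
F5 | step 9 | (2Z,5E,7R,8S,9Z)-7,8-dihydroxy-3,9-dimethylcyclodeca-2,5,9-trien-1-one | O=C1/C=C(/C)C/C=C/[C@@H](O)[C@@H](O)/C(C)=C\1
F6 | step 9 | C7–C8 trans-epoxide of F5, oxirane oxygen at C7 anti to O6 | O=C1/C=C(/C)C[C@H]2O[C@@H]2[C@@H](O)[C@@H](O)/C(C)=C\1
F7 | step 9 | O6 (diethoxyphosphoryl)acetate of F6 | O=C1/C=C(/C)C[C@H]2O[C@@H]2[C@@H](OC(=O)CP(=O)(OCC)OCC)[C@@H](O)/C(C)=C\1
F8 | step 9 | O5-triethylsilyl ether of F7 | O=C1/C=C(/C)C[C@H]2O[C@@H]2[C@@H](OC(=O)CP(=O)(OCC)OCC)[C@@H](O[Si](CC)(CC)CC)/C(C)=C\1
F9 | step 9 | C8 epimer of 27 | C=C1C(=O)O[C@@H]2[C@H]1[C@H](O)C/C(C)=C\C(=O)/C=C(/C)[C@@H]2O[Si](CC)(CC)CC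
F10 | step 15 | O6 allyl malonate of 20 | O=C1/C=C(/C)C/C=C\[C@@H](OC(=O)CC(=O)OCC=C)[C@@H](O)/C(C)=C\1
F11 | step 15 | O5-triethylsilyl ether of F10 | O=C1/C=C(/C)C/C=C\[C@@H](OC(=O)CC(=O)OCC=C)[C@@H](O[Si](CC)(CC)CC)/C(C)=C\1
F12 | step 15 | C7–C8 cis-epoxide of F11, oxirane trans to O6 | O=C1/C=C(/C)C[C@@H]2O[C@@H]2[C@@H](OC(=O)CC(=O)OCC=C)[C@@H](O[Si](CC)(CC)CC)/C(C)=C\1
F13 | step 15 | α-(allyloxycarbonyl) lactone with free C8 hydroxyl (C11 unspecified) | C=CCOC(=O)C1C(=O)O[C@@H]2[C@H]1[C@@H](O)C/C(C)=C\C(=O)/C=C(/C)[C@@H]2O[Si](CC)(CC)CC
F14 | step 12 | O5,O6-bis(triethylsilyl) ether of 20 | O=C1/C=C(/C)C/C=C\[C@@H](O[Si](CC)(CC)CC)[C@@H](O[Si](CC)(CC)CC)/C(C)=C\1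
F15 | step 12 | O5-triethylsilyl ether of 20 (O6 hydroxyl free) | O=C1/C=C(/C)C/C=C\[C@@H](O)[C@@H](O[Si](CC)(CC)CC)/C(C)=C\1
F16 | step 7 | 6-[1-hydroxy-2-(phenylselanyl)ethyl]-4,5-(isopropylidenedioxy)-3-methylcyclohex-2-en-1-one (carbinol centre unspecified) | O=C1C=C(C)[C@@H]2OC(C)(C)O[C@@H]2[C@H]1C(O)C[Se]c1ccccc1
A1 | alternative 1 | O5-triethylsilyl ether of the target (identical with 29) | C=C1C(=O)O[C@@H]2[C@H]1[C@@H](OC(=O)/C(C)=C/C)C/C(C)=C\C(=O)/C=C(/C)[C@@H]2O[Si](CC)(CC)CC
A2 | alternative 1 | seco Z-alkenyl iodide / Z-alkenyl tributylstannane on the preformed lactone | C=C1C(=O)O[C@H]([C@H]1[C@@H](OC(=O)/C(C)=C/C)C/C(C)=C\[Sn](CCCC)(CCCC)CCCC)[C@@H](O[Si](CC)(CC)CC)/C(C)=C\I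
A3 | alternative 2 | macrocyclic Z,Z-dienone with C5 carbinol and endocyclic C7=C11 butenolide | CC(C)(C)[Si](C)(C)OCC1=C2[C@@H](OC(=O)/C(C)=C/C)C/C(C)=C\C(=O)/C=C(/C)[C@H](O)[C@@H]2OC1=O
A4 | alternative 2 | 4-methylfuran tethered to the butenolide | CC(C)(C)[Si](C)(C)OCC1=C([C@@H](OC(=O)/C(C)=C/C)C/C(C)=C\c2cc(C)co2)COC1=O
A5 | alternative 2 | Z-4-oxo-enal from furan opening | CC(C)(C)[Si](C)(C)OCC1=C([C@@H](OC(=O)/C(C)=C/C)C/C(C)=C\C(=O)/C=C(/C)C=O)COC1=O
A6 | alternative 3 | C8 alcohol of the O5-silylated macrocycle (identical with 27) | C=C1C(=O)O[C@@H]2[C@H]1[C@@H](O)C/C(C)=C\C(=O)/C=C(/C)[C@@H]2O[Si](CC)(CC)CC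
A7 | alternative 3 | C8 aldehyde with the 2-silyloxydiene side chain | C=C1C(=O)O[C@H]([C@H]1C=O)[C@@H](O[Si](CC)(CC)CC)/C(C)=C\C(O[Si](C)(C)C)=CC(C)=C
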